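# Proposed synthesis of CNP0197096.3, a daucane 2‑acetate 6‑veratroate with a trans‑fused 8,9‑oxirane

Numbering used throughout: C1 methylated ring‑fusion carbon, C2 acetoxy carbon, C3 methylene, C4 isopropyl carbinol carbon, C5 ring‑fusion CH, C6 veratroyloxy carbon, C7 methylene, C8 (methyl) and C9 oxirane carbons, C10 carbinol carbon. The α face is the face of the bicycle that carries O2, O4, H5, O6 and O10; the β face carries the C1 methyl and the isopropyl group.

Assumption: the oxirane descriptors are taken as written; they put C7 and C10 on opposite sides of the three‑membered ring (C8 methyl α, O–C8 β, O–C9 α), so the target contains the oxide of an (E)‑cycloheptene, a strained ring fusion of the kind that is isolable in the carbocyclic parent (trans‑bicyclo[5.1.0]octane), and the end game is built to deliver exactly that unit.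

## The problem

The target is a daucane: a cyclopentane and a cycloheptane fused trans through the quaternary, methylated C1 and through C5, with eight stereocentres (C1, C2, C4, C5, C6, C8, C9, C10) and every ring carbon except C3 and C7 functionalised. Five oxygens sit on the α face and must be told apart: the tertiary C4 and secondary C10 hydroxyls stay free, O2 carries an acetate, O6 a veratroate, and the oxirane oxygen is bound to C9 on this face. Only C4 can be bought in enantiopure form, so it has to govern the rest: directly through its oxygen for C5 and C6, and indirectly, through the face on which the seven‑membered ring is attached at C1, for C10 and C2. The oxirane is the unusual element: C8 holds its methyl group on the α face and its oxygen on the β face, so C7 and C10 stand trans across the three‑membered ring, as in the oxide of an (E)‑cycloheptene. No epoxidation of the Z‑configured ring alkene, directed or not, and no halohydrin closure can give this arrangement; it requires syn oxygen transfer to the E isomer of the C8=C9 bond, which only light can provide, and the photochemistry must come before the light‑absorbing veratroate is attached. The strained oxirane is acid‑sensitive and the esters are hydride‑sensitive, so both must follow the steps that turn a carboxyl group into the C8 methyl. The trans ring fusion puts C6 on the same side of the cyclopentane as the isopropyl group and the C1 methyl, which is unlikely to be the more stable arrangement next to a C6 ketone, so C5 should not be left to enolate equilibration. The enabling feature is the seven‑membered ring itself: C5–C6 and C8–C9 are oxidised two‑carbon units separated by the C7 methylene, a cyclohepta‑1,4‑diene in disguise, and the bond opposite C7 joins the quaternary C1 to the oxygenated C10, the σ‑bond formed when a cis‑divinylcyclopropane built on C6, C7 and C8 rearranges.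

## Retrosynthesis

**C10 silyl ether last (32 from 31).** Only the O10–Si bond is cut. Keeping O10 silylated until the veratroate is in place makes the acylation at O6 unambiguous; the neighbouring choice, acylating a C6/C10 diol beside the oxirane, would rest on a rate difference between two hindered secondary alcohols. The precursor differs from the target only by the protecting group. The forward step must cleave a hindered neopentyl silyl ether without acid (oxirane) and without leaving a free alkoxide next to the cis O2 acetate.

**Veratroate (31 from 29 and 30).** The acyl–oxygen bond is cut to diol 29 and acid chloride 30. The ester is placed after the oxirane and not before it because a dimethoxybenzoate absorbs at 254 nm and is an energy sink, so it would shut down the sensitised isomerisation on which the oxirane depends. The forward step is a DMAP acylation of the only free secondary hydroxyl under basic conditions that the oxirane tolerates.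

**Oxirane (29 from 28, 28 from 27).** Both C–O bonds are cut together, back to the E‑configured alkene 28, which is handled as its AgNO3 complex 27. Cutting only one C–O bond (closure of a halohydrin or a diol monosulfonate) would need the oxygen nucleophile and the leaving group antiperiplanar although they are cis on the ring, and the tertiary C8 alkoxide would sooner start a semipinacol shift. Any epoxidation of the Z alkene gives the cis‑fused isomer. Syn oxygen transfer to 28 is stereospecific and the ring chain leaves only one face open, so two stereocentres are traded for the sense of twist of one alkene. The forward step needs a neutral oxidant that reacts at −78 °C.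

**E‑alkene (27 from 26).** No bond is cut; the configuration of C8=C9 is inverted. Thermal generation by elimination from 8,9‑difunctionalised precursors would need those precursors and temperatures at which an (E)‑cycloheptene does not survive. Sensitised photoisomerisation in the cold with capture of the E isomer by silver is the alternative that fits. The precursor 26 is the ordinary Z alkene and has no chromophore that absorbs at 254 nm. The forward step must produce one sense of twist, and the angular C1 methyl is expected to decide it.

**C5–H and C6–O together (26 from 24, 24 from 23, 23 from 22).** Both bonds lie on the α face, next to O4, and are cut together to the C5=C6 alkene 23 with a free C4 hydroxyl, which comes from 22 by selective loss of the triethylsilyl group. The neighbouring choices are weaker. A C6 ketone would need protonation at C5 to the probably less stable epimer and then hydride delivery from the more crowded face. Hydroboration would need facial selectivity and selectivity over the C8=C9 bond. A silicon hydride tethered to O4 (24) turns the problem into a cis addition delivered from O4, so two stereocentres are traded for one trisubstituted alkene. The forward reaction must be a 5‑endo hydrosilylation followed by C–Si oxidation with retention.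

**Acetate, C2 carbinol and C8 methyl (22 from 21, 21 from 19, 19 from 18).** The acetate is cut at the point where O2 is the only free hydroxyl, and the C2–H bond and two C–H bonds of the C8 methyl are traced back to keto ester 18. One hydride reagent reduces ketone and ester, and the primary allylic alcohol is then deoxygenated. These reductions have to come before any ester is in place. At this stage C5 is still sp2, so the two out‑of‑plane groups on C1 are the methyl (β) and C10 with its silyloxy group (α, cis to C2). The forward step relies on hydride arriving from the methyl side.

**C6–H (18 from 17, 17 from 16).** The vinylic hydrogen at C6 is exchanged for oxygen, through enol triflate 17 back to the silyl enol ether 16. The oxygen is taken out and later put back for a reason: the silyloxy group makes C6=C7 of the diene the nucleophilic alkene despite the conjugated C2 ketone, and it comes free from a methyl ketone that the C2 oxidation needs anyway. The price is two steps.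

**Key disconnection (16 from 10 and 14).** C1–C10 and C7–C8 are cut, through a transient C6–C8 bond. Other cuts of the seven‑membered ring (an aldol at C5–C6, an alkylation at C9–C10) build one bond and at most one stereocentre. This cut forms the quaternary C1 and the C10 carbinol in one event, with their relative configuration fixed by alkene geometry. The bicyclic product with three stereocentres is reduced to a monocyclic diene with one stereocentre (10, carrying C1–C7) and an achiral diazo ester (14, carrying C8–C10 and the future C8 methyl). The forward reaction must select the C6=C7 bond, give the cis‑divinylcyclopropane, keep the E enol ether, and join C10 to the α face of C1.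

**Diene (10 from 8, 8 from 7, then 6, 5, 4, 2, 1).** Enol silylation of the acetyl group, γ‑oxidation of the enone at C2, methyl addition and oxidation at C6, and an ozonolysis/aldol ring contraction lead back to (S)‑terpinen‑4‑ol (1), which supplies C4 with the right configuration; the optical purity of the commercial material fixes that of everything downstream and has to be checked. The C2 ketone is left unmasked on purpose. A dioxolane would have to be placed on one of two enone carbonyls (C2 or C6) with nothing to choose between them, and an sp2 C2 is the smallest neighbour C1 can have in the rearrangement.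

**Diazo ester (14 from 13, 13 from 11 and 12).** The bond between the diazo carbon and the carbinol carbon is cut (aldol‑type addition of ethyl diazoacetate 12 to aldehyde 11), and the enol ether comes from dehydration. Silylating an aldehyde enolate would give mainly the Z enol ether; dehydration of the adduct forms the conjugated, less crowded E alkene that the rearrangement needs.

## Roads not taken

**Alternative 1: intramolecular nitrile oxide cycloaddition.** The cut is C1–C10 together with O–C2. In the forward sense the Z‑enal oxime A1 is oxidised with NaOCl and the resulting dipole adds across the C1=C2 bond of the cyclopentene, closing the seven‑membered ring and an isoxazoline in A2.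
- Merits: the quaternary C1 is formed together with the C2 oxygen, cis to C10 by necessity. This is better than the chosen plan, which leaves C2 to a hydride reduction (step 13). The C8 methyl and the C8=C9 bond are also already present, which saves the ester‑to‑methyl steps.
- Weak points: a seven‑membered ring is closed through a conjugated nitrile oxide that needs a Z alkene and can dimerise. The dipole adds to a trisubstituted alkene under facial control only from the remote C4. C10 emerges at the ketone oxidation level (C=N), so reductive N–O cleavage leaves a C10 reduction still to be controlled. C5 is left undefined next to a C6 ketone, the enolisable arrangement avoided here.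
- Comparison: A1 needs an acyclic Z‑trisubstituted alkene and a C5–C6 union, so it is not shorter. The chosen plan is weaker at C2 but delivers C10 with the right oxidation level and configuration, and controls C5/C6 with a tether. Like the other two roads, this one ends at a Z‑configured C8=C9 bond and would need the same photochemical end game, so that part does not discriminate.

**Alternative 2: carbenoid C–H insertion forming the cyclopentane.** The cut is C4–C5. Rh2(OAc)4 converts the diazoketone A3 into a carbenoid that inserts into the C4–H bond next to the silyloxy group with retention, giving the acetylcyclopentane A4.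
- Merits: 1,5‑insertion into a tertiary C–H bond activated by oxygen is dependable and stereoretentive. C2 and C10 are set by open‑chain methods before the ring closes, so C2 does not hang on a late reduction; in that respect this road is the safer one. A4 keeps a vinyl iodide for the later ring closure.
- Weak points: the step closes the five‑membered ring, which the chosen plan buys from terpinen‑4‑ol with C4 in place. C1 (quaternary, between two oxygenated stereocentres), C2, C4 and C10 all have to be built in an acyclic chain. The seven‑membered ring still has to be closed afterwards, and C5 is again undefined next to the acetyl group.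
- Comparison: the step count is clearly higher and the key step forms none of the seven‑membered ring. The chosen key step closes that ring and sets two stereocentres at once.

**Alternative 3: intramolecular Buchner ring expansion.** The cut is C1–C5 together with C1–C10. Rh2(OAc)4 decomposes the α‑methyl diazoketone A5; the carbenoid adds across the ipso–ortho bond of the anisole and the norcaradiene opens to the cycloheptatrienone A6.
- Merits: both rings arise in one step from a flat arene, with the C8 methyl, the C6 oxygen (as enol ether) and the C2 ketone in place. This is the shortest way to the bicyclic skeleton, shorter than the chosen route, and it needs neither an ester‑to‑methyl conversion nor a deoxygenation at C6.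
- Weak points: C4 becomes a benzylic tertiary carbinol that must be made enantioselectively without the chiral pool. The α‑methyl carbenoid has a competing 1,2‑hydride shift and must choose the unsubstituted ortho bond. A6 has no oxygen at C10 and one double bond too many, so the conjugated triene must be converted into the C10 carbinol, a single C8=C9 alkene and a C7 methylene with no directing group.
- Comparison: the chosen plan spends four extra steps (two at C6, two on the C8 methyl). In return C10 arrives oxygenated with defined configuration, and the C5=C6 bond has its own directing hydroxyl before the C8=C9 bond is left alone for the photochemical end game.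

Key step: step 10

## Route

Step 1
Reactants: 1 (S)-terpinen-4-ol
Product: 2 (S)-terpinen-4-ol triethylsilyl ether
Conditions: Et3SiOTf, 2,6-lutidine, CH2Cl2, 0 → 23 °C
Reagents that add atoms: triethylsilyl trifluoromethanesulfonate, CC[Si](CC)(CC)OS(=O)(=O)C(F)(F)F
Why: Silylation of a tertiary alcohol with a silyl triflate and a hindered pyridine base is routine. The ether masks O4 through the ozonolysis, Grignard, enolate and carbenoid steps and can later be removed in the presence of a tert-butyldimethylsilyl ether.

Step 2
Reactants: 2 (S)-terpinen-4-ol triethylsilyl ether
Product: 4 (S)-3-isopropyl-6-oxo-3-(triethylsilyloxy)heptanal, via secondary ozonide 3 (not isolated)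
Conditions: O3, CH2Cl2, −78 °C; then Me2S, −78 → 23 °C
Reagents that add atoms: ozone, [O-][O+]=O
Why: Ozonolysis of the only C=C bond with reductive work-up gives the keto aldehyde. The silyloxy carbon is not involved and keeps the configuration of 1.

Step 3
Reactants: 4 (S)-3-isopropyl-6-oxo-3-(triethylsilyloxy)heptanal
Product: 5 2-methyl-5-isopropyl-5-(triethylsilyloxy)cyclopent-1-ene-1-carbaldehyde (C4 as in 1)
Conditions: piperidine (cat.), AcOH (cat.), toluene, 80 °C
Reagents that add atoms: none
Why: This is the amine-catalysed intramolecular aldol condensation used to contract ozonised 1-methylcyclohexenes; the aldehyde enamine adds to the methyl ketone in a 5-exo closure. Ring closure is intramolecular and should outrun loss of the β-silyloxy group, and after dehydration that group sits on a carbon attached to an sp2 centre and can no longer be eliminated.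

Step 4
Reactants: 5 2-methyl-5-isopropyl-5-(triethylsilyloxy)cyclopent-1-ene-1-carbaldehyde
Product: 6 1-[2-methyl-5-isopropyl-5-(triethylsilyloxy)cyclopent-1-en-1-yl]ethan-1-ol (both carbinol epimers)
Conditions: MeMgBr, THF, −78 → 0 °C
Reagents that add atoms: methylmagnesium bromide, C[Mg]Br
Why: Grignard 1,2-addition to the formyl group supplies C7. The new carbinol centre is oxidised in the next step, so its configuration does not matter.

Step 5
Reactants: 6 1-[2-methyl-5-isopropyl-5-(triethylsilyloxy)cyclopent-1-en-1-yl]ethan-1-ol
Product: 7 1-[2-methyl-5-isopropyl-5-(triethylsilyloxy)cyclopent-1-en-1-yl]ethan-1-one (methyl enone)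
Conditions: Dess–Martin periodinane, NaHCO3, CH2Cl2, 23 °C
Reagents that add atoms: none
Why: Dess–Martin oxidation of a secondary allylic alcohol under buffered conditions. There is no epimerisable centre and the silyl ether is inert.

Step 6
Reactants: 7 methyl enone
Product: 8 3-acetyl-2-methyl-4-isopropyl-4-(triethylsilyloxy)cyclopent-2-en-1-one (enedione, C2 ketone)
Conditions: Pd(OH)2/C (5 mol%), tBuOOH (5 equiv), K2CO3 (0.25 equiv), CH2Cl2, 23 °C
Reagents that add atoms: tert-butyl hydroperoxide, CC(C)(C)OO
Why: This is the palladium/hydroperoxide allylic oxidation of an enone at its γ position to the ene-1,4-dione. Of the two γ positions the ring methylene C2 should react before the methyl group (secondary against primary C–H abstraction), and C3 is not allylic.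

Step 7
Reactants: 8 enedione
Product: 10 3-[1-(tert-butyldimethylsilyloxy)ethenyl]-2-methyl-4-isopropyl-4-(triethylsilyloxy)cyclopent-2-en-1-one (siloxydiene), via lithium enolate 9 (not isolated)
Conditions: LiN(SiMe3)2, THF, −78 °C; then tBuMe2SiOTf, −78 → −40 °C
Reagents that add atoms: tert-butyldimethylsilyl trifluoromethanesulfonate, CC(C)(C)[Si](C)(C)OS(=O)(=O)C(F)(F)F
Why: Kinetic deprotonation with a bulky amide should take the acetyl methyl group and not the C3 methylene, which is neopentyl beside the fully substituted C4; O-silylation gives the 2-silyloxydiene. The C2 ketone stays free because no reagent could tell it from the C6 ketone for ketalisation, and because an sp2 C2 keeps C1 open for the rearrangement.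

Step 8
Reactants: 11 (tert-butyldimethylsilyloxy)acetaldehyde; 12 ethyl diazoacetate
Product: 13 ethyl 4-(tert-butyldimethylsilyloxy)-2-diazo-3-hydroxybutanoate (racemic)
Conditions: DBU (10 mol%), MeCN, 0 → 23 °C
Reagents that add atoms: none
Why: Base-catalysed aldol-type addition of the acidic C–H bond of a diazoacetate to an aldehyde. The carbinol centre is removed in the next step.

Step 9
Reactants: 13 ethyl 4-(tert-butyldimethylsilyloxy)-2-diazo-3-hydroxybutanoate
Product: 14 ethyl (E)-4-(tert-butyldimethylsilyloxy)-2-diazobut-3-enoate
Conditions: POCl3, Et3N, CH2Cl2, 0 °C; used at once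
Reagents that add atoms: none
Why: Dehydration of a β-hydroxy-α-diazo ester with POCl3 and amine base is an established route to vinyldiazoacetates. Loss of the proton next to the silyloxy group gives the conjugated enol ether, and the less crowded E isomer should predominate; E geometry is what the rearrangement translates into the C10 configuration.

Step 10
Reactants: 10 siloxydiene; 14 ethyl (E)-4-(tert-butyldimethylsilyloxy)-2-diazobut-3-enoate
Product: 16 bicyclic cyclohepta-1,4-diene with C8 ethyl ester on C8=C9, C10 tert-butyldimethylsilyl ether trans to the C1 methyl, C2 ketone, C4 triethylsilyl ether and C5=C6 silyl enol ether (C10 attached to the α face of the cyclopentene, C1 methyl β), via divinylcyclopropane 15 (not isolated)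
Conditions: Rh2(R-DOSP)4 [dirhodium tetrakis((R)-N-(dodecylbenzenesulfonyl)prolinate)] (2 mol%), 14 (2.5 equiv) added over 3 h, hexanes, −40 → 23 °C; then 60 °C
Reagents that add atoms: none
Why: The dirhodium carboxylate turns 14 into a rhodium vinylcarbenoid that adds to the terminal C6=C7 silyl enol ether of 10 in a non-synchronous [2+1] step, giving cyclopropane 15 with the two alkenyl groups cis. 15 then undergoes the divinylcyclopropane Cope rearrangement through a boat transition state, in which the C6–C8 bond (weakened by the silyloxy donor on C6 and the ester on C8) breaks while C1–C10 forms. The closest known reaction type is the rhodium vinylcarbenoid/diene formal (4+3) cycloaddition, including cases in which a ring-embedded, fully substituted diene terminus becomes a quaternary carbon. The three-membered ring closes by carbenoid addition and the seven-membered ring by a concerted [3,3] ring expansion, so no end-on cyclisation is involved. C10 is controlled by the E enol ether, which the boat places trans to the C1 methyl and cis to C2. C1 is controlled by the absolute configuration of 15, which fixes the cyclopentene face that C10 joins; the chiral catalyst sets it and the isopropyl group shields the β face, and whether the R catalyst written here or its antipode is the matched one has to be settled in the first run. Site selectivity for C6=C7 over C5=C1 and the ketone rests on the silyloxy activation against a tetrasubstituted, carbonyl-deactivated alkene. Attack at the carbenoid carbon in preference to the vinyl terminus rests on the 4-substituent and the hydrocarbon solvent, which also disfavours zwitterionic opening of 15.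

Step 11
Reactants: 16 bicyclic silyl enol ether
Product: 17 C6 enol triflate (C5=C6–OTf; otherwise as 16)
Conditions: CsF, PhNTf2, DME, 23 °C
Reagents that add atoms: N-phenylbis(trifluoromethanesulfonimide), O=S(=O)(N(c1ccccc1)S(=O)(=O)C(F)(F)F)C(F)(F)F
Why: Fluoride cleaves only the silyl enol ether (the alkyl silyl ethers are inert to CsF in DME), and the caesium enolate is sulfonylated on oxygen by the triflimide present from the start, before it can exchange protons with C7 or C3. This is a known direct conversion of tert-butyldimethylsilyl enol ethers into enol triflates, and it prepares removal of the C6 oxygen now that it has served in the key step.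

Step 12
Reactants: 17 C6 enol triflate
Product: 18 keto ester with C5=C6–H (C2 ketone, C8 ethyl ester, C4 and C10 silyl ethers)
Conditions: Pd(OAc)2 (5 mol%), PPh3, HCO2H, Bu3N, DMF, 60 °C
Reagents that add atoms: none
Why: Palladium-catalysed formate reduction of an enol triflate (oxidative addition, decarboxylation of the formate, reductive elimination) replaces OTf by H without moving the double bond. The amine is mild enough to leave the β-silyloxy ketone alone.

Step 13
Reactants: 18 keto ester
Product: 19 diol with C2 hydroxyl on the α face and C8 hydroxymethyl
Conditions: iBu2AlH (5 equiv), CH2Cl2, −78 → −40 °C; aq. potassium sodium tartrate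
Reagents that add atoms: none
Why: iBu2AlH reduces the conjugated ester to the allylic alcohol and the ketone to the carbinol in one step. With C5 still sp2, the α face of C2 is covered by C10 and its silyloxy group (cis to C2) and by the C4 silyl ether, so hydride should arrive from the side of the C1 methyl and leave the C2 hydroxyl on the α face.

Step 14
Reactants: 19 diol
Product: 21 C2 alcohol with C8 methyl, via allylic mesylate 20 (not isolated)
Conditions: MsCl (1.1 equiv), Et3N, THF, −40 °C; then LiEt3BH, −40 → 0 °C
Reagents that add atoms: none
Why: The primary allylic alcohol is sulfonylated well before the neopentyl C2 carbinol, and hydride displaces the mesylate directly (SN2) to give the methyl group with C8=C9 in place. Attack at C9 with allylic shift is blocked by the substituted C10.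

Step 15
Reactants: 21 C2 alcohol
Product: 22 C2 acetate
Conditions: Ac2O, DMAP, Et3N, CH2Cl2, 23 → 40 °C
Reagents that add atoms: acetic anhydride, CC(=O)OC(C)=O
Why: DMAP-catalysed acetylation of the only free hydroxyl in the molecule, so the site of the acetate is unambiguous. All hydride steps are finished, so the ester is safe from here on.

Step 16
Reactants: 22 C2 acetate
Product: 23 tertiary C4 alcohol (C10 tert-butyldimethylsilyl ether retained)
Conditions: HF·pyridine, pyridine, THF, 0 → 23 °C
Reagents that add atoms: none
Why: Buffered HF·pyridine cleaves triethylsilyl ethers considerably faster than tert-butyldimethylsilyl ethers, and the C10 ether is additionally neopentyl. The acidic medium does not move the acetate.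

Step 17
Reactants: 23 tertiary C4 alcohol
Product: 24 C4 dimethylsilyl (Si–H) ether
Conditions: Me2SiHCl, Et3N, DMAP (cat.), CH2Cl2, 0 → 23 °C; filtered and used crude
Reagents that add atoms: chlorodimethylsilane, C[SiH](C)Cl
Why: The small chlorosilane silylates even the hindered tertiary alcohol. This installs the Si–H tether on O4, the oxygen that shares a face with the hydrogen and oxygen needed at C5 and C6.

Step 18
Reactants: 24 C4 dimethylsilyl ether
Product: 26 diol with C6 hydroxyl and C5 hydrogen on the α face (trans ring fusion; C4 hydroxyl free; Z-8,9-alkene), via oxasilolane 25 (not isolated)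
Conditions: Pt2(dvtms)3 (Karstedt's catalyst, 2 mol% Pt), toluene, 60 °C; then KF, KHCO3, 30% H2O2, THF/MeOH, 23 °C
Reagents that add atoms: hydrogen peroxide, OO
Why: Intramolecular hydrosilylation of an allylic hydrosilyl ether (5-endo, cis addition) places silicon on C6 and hydrogen on C5, both from the face of O4, and Tamao–Fleming oxidation replaces silicon by hydroxyl with retention. The tether thus sets C5 and C6 together, and the C8=C9 bond is out of its reach.

Step 19
Reactants: 26 diol with Z-8,9-alkene
Product: 27 AgNO3 complex of the (E)-8,9-alkene (C7 turned to the β face, C10 to the α face; C8 methyl α, H9 β)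
Conditions: hν (254 nm, quartz), methyl benzoate (2 equiv), Et2O/hexanes, −50 °C, closed flow loop through AgNO3 on silica gel; complex eluted with cold acetone
Reagents that add atoms: silver nitrate, [Ag+].[O-][N+](=O)[O-]
Why: This is the aromatic-ester-sensitised Z→E photoisomerisation by which trans-cycloheptenes are made; the cold flow loop keeps the thermally labile E isomer alive until AgNO3 on the column binds it and so drains the photostationary mixture toward 27. The substrate has no chromophore of its own at 254 nm, which is why the veratroate is still absent. Of the two senses of twist only the one that turns C10 to the α face and C7 to the β face leaves the angular C1 methyl outside the ring, so a single planar-chiral E isomer is expected, with the C8 methyl on the α face.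

Step 20
Reactants: 27 AgNO3 complex of the (E)-8,9-alkene
Product: 29 trans-fused 8,9-oxirane (O β at C8 with the methyl α, O α at C9; C4,C6-diol, C2 acetate, C10 silyl ether), via free E-alkene 28 (not isolated)
Conditions: Bu4NCl (1.0 equiv), CH2Cl2, −78 °C; then dimethyldioxirane (1.2 equiv) in acetone, −78 → −40 °C
Reagents that add atoms: dimethyldioxirane, CC1(C)OO1
Why: Chloride precipitates the silver and frees 28, and dimethyldioxirane then transfers oxygen in a concerted syn addition, the way dioxiranes and peracids convert trans-cyclooctenes into their trans-fused oxides and OsO4 adds to silver-liberated trans-cycloheptenes. The ring chain covers the inner face of the twisted double bond, so oxygen can only arrive on the open face; with C7 and C10 held trans this puts it β at C8 (methyl α) and α at C9, the required configuration. The strained alkene should react at −78 °C, where thermal return to the Z isomer is slow and the other functional groups are inert, and the neutral reagent leaves only acetone.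

Step 21
Reactants: 29 trans-fused 8,9-oxirane; 30 3,4-dimethoxybenzoyl chloride
Product: 31 C6 veratroate (C2 acetate, C4 hydroxyl, C10 silyl ether, trans-fused oxirane)
Conditions: DMAP, Et3N, CH2Cl2, 0 → 23 °C
Reagents that add atoms: none
Why: DMAP-promoted acylation of the only free secondary hydroxyl; the tertiary C4 hydroxyl does not react and O10 is still silylated, so the site is unambiguous. The basic medium leaves the strained oxirane alone, and the aromatic ester is introduced only now because it would absorb the 254 nm light and quench the sensitiser of step 19.

Step 22
Reactants: 31 C6 veratroate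
Product: 32 target CNP0197096.3
Conditions: Bu4NF (3 equiv), AcOH (3 equiv), THF, 0 → 23 °C
Reagents that add atoms: none
Why: Acetic acid-buffered fluoride cleaves the last silyl ether without the strong acid that would open the strained tertiary oxirane and without leaving a free alkoxide that could move the acetate from O2 to the cis O10 or attack the oxirane. Both esters and the tertiary alcohol are inert under these conditions.

## Compound list

1 | (S)-terpinen-4-ol | CC1=CC[C@](O)(C(C)C)CC1 | starting material
2 | (S)-terpinen-4-ol triethylsilyl ether | CC1=CC[C@](O[Si](CC)(CC)CC)(C(C)C)CC1 | intermediate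
3 | secondary ozonide of 2 (mixture at the two trioxolane carbons) | CC12CC[C@@](O[Si](CC)(CC)CC)(C(C)C)CC(OO1)O2 | intermediate
4 | (S)-3-isopropyl-6-oxo-3-(triethylsilyloxy)heptanal | O=CC[C@](O[Si](CC)(CC)CC)(C(C)C)CCC(C)=O | intermediate
5 | 2-methyl-5-isopropyl-5-(triethylsilyloxy)cyclopent-1-ene-1-carbaldehyde, C4 as in 1 | O=CC1=C(C)CC[C@@]1(O[Si](CC)(CC)CC)C(C)C | intermediate
6 | 1-[2-methyl-5-isopropyl-5-(triethylsilyloxy)cyclopent-1-en-1-yl]ethan-1-ol, both carbinol epimers | CC(O)C1=C(C)CC[C@@]1(O[Si](CC)(CC)CC)C(C)C | intermediate
7 | 1-[2-methyl-5-isopropyl-5-(triethylsilyloxy)cyclopent-1-en-1-yl]ethan-1-one | CC(=O)C1=C(C)CC[C@@]1(O[Si](CC)(CC)CC)C(C)C | intermediate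
8 | 3-acetyl-2-methyl-4-isopropyl-4-(triethylsilyloxy)cyclopent-2-en-1-one | CC(=O)C1=C(C)C(=O)C[C@@]1(O[Si](CC)(CC)CC)C(C)C | intermediate
9 | lithium enolate of 8 at the acetyl group | [Li+].[O-]C(=C)C1=C(C)C(=O)C[C@@]1(O[Si](CC)(CC)CC)C(C)C | intermediate
10 | 3-[1-(tert-butyldimethylsilyloxy)ethenyl]-2-methyl-4-isopropyl-4-(triethylsilyloxy)cyclopent-2-en-1-one | C=C(O[Si](C)(C)C(C)(C)C)C1=C(C)C(=O)C[C@@]1(O[Si](CC)(CC)CC)C(C)C | intermediate
11 | (tert-butyldimethylsilyloxy)acetaldehyde | O=CCO[Si](C)(C)C(C)(C)C | starting material
12 | ethyl diazoacetate | CCOC(=O)C=[N+]=[N-] | starting material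
13 | ethyl 4-(tert-butyldimethylsilyloxy)-2-diazo-3-hydroxybutanoate, racemic | CCOC(=O)C(=[N+]=[N-])C(O)CO[Si](C)(C)C(C)(C)C | intermediate
14 | ethyl (E)-4-(tert-butyldimethylsilyloxy)-2-diazobut-3-enoate | CCOC(=O)C(=[N+]=[N-])/C=C/O[Si](C)(C)C(C)(C)C | intermediate
15 | cis-divinylcyclopropane on C6, C7, C8 (silyloxy on C6, ester and E-silyloxyvinyl on C8, alkenyl groups cis) | CCOC(=O)[C@@]1(/C=C/O[Si](C)(C)C(C)(C)C)C[C@]1(O[Si](C)(C)C(C)(C)C)C2=C(C)C(=O)C[C@@]2(O[Si](CC)(CC)CC)C(C)C | intermediate
16 | bicyclic cyclohepta-1,4-diene: C8 ethyl ester, C10 OTBS trans to C1 methyl, C2 ketone, C4 OTES, C5=C6 TBS enol ether | CCOC(=O)C1=C[C@H](O[Si](C)(C)C(C)(C)C)[C@]2(C)C(=O)C[C@@](O[Si](CC)(CC)CC)(C(C)C)C2=C(O[Si](C)(C)C(C)(C)C)C1 | intermediate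
17 | C6 enol triflate of the bicycle | CCOC(=O)C1=C[C@H](O[Si](C)(C)C(C)(C)C)[C@]2(C)C(=O)C[C@@](O[Si](CC)(CC)CC)(C(C)C)C2=C(OS(=O)(=O)C(F)(F)F)C1 | intermediate
18 | keto ester with C5=C6–H | CCOC(=O)C1=C[C@H](O[Si](C)(C)C(C)(C)C)[C@]2(C)C(=O)C[C@@](O[Si](CC)(CC)CC)(C(C)C)C2=CC1 | intermediate
19 | diol: C2 hydroxyl (α face), C8 hydroxymethyl | OCC1=C[C@H](O[Si](C)(C)C(C)(C)C)[C@]2(C)[C@H](O)C[C@@](O[Si](CC)(CC)CC)(C(C)C)C2=CC1 | intermediate
20 | primary allylic mesylate of 19 | CS(=O)(=O)OCC1=C[C@H](O[Si](C)(C)C(C)(C)C)[C@]2(C)[C@H](O)C[C@@](O[Si](CC)(CC)CC)(C(C)C)C2=CC1 | intermediate
21 | C2 alcohol with C8 methyl | CC1=C[C@H](O[Si](C)(C)C(C)(C)C)[C@]2(C)[C@H](O)C[C@@](O[Si](CC)(CC)CC)(C(C)C)C2=CC1 | intermediate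
22 | C2 acetate | CC1=C[C@H](O[Si](C)(C)C(C)(C)C)[C@]2(C)[C@H](OC(C)=O)C[C@@](O[Si](CC)(CC)CC)(C(C)C)C2=CC1 | intermediate
23 | C2 acetate with free tertiary C4 hydroxyl | CC1=C[C@H](O[Si](C)(C)C(C)(C)C)[C@]2(C)[C@H](OC(C)=O)C[C@@](O)(C(C)C)C2=CC1 | intermediate
24 | C4 dimethylsilyl (Si–H) ether | CC1=C[C@H](O[Si](C)(C)C(C)(C)C)[C@]2(C)[C@H](OC(C)=O)C[C@@](O[SiH](C)C)(C(C)C)C2=CC1 | intermediate
25 | oxasilolane bridging O4 and C6 (Si and H5 on the α face) | C[Si]3(C)[C@@H]1CC(C)=C[C@H](O[Si](C)(C)C(C)(C)C)[C@]2(C)[C@H](OC(C)=O)C[C@@](O3)(C(C)C)[C@@H]12 | intermediate
26 | C4,C6-diol, trans-fused, C2 acetate, C10 OTBS, Z-8,9-alkene | O[C@@H]1CC(C)=C[C@H](O[Si](C)(C)C(C)(C)C)[C@]2(C)[C@H](OC(C)=O)C[C@@](O)(C(C)C)[C@@H]12 | intermediate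
27 | AgNO3 complex of the (E)-8,9-alkene of 26 (C7 turned to the β face, C10 to the α face; C8 methyl α, H9 β) | O[C@@H]1C/C(C)=C/[C@H](O[Si](C)(C)C(C)(C)C)[C@]2(C)[C@H](OC(C)=O)C[C@@](O)(C(C)C)[C@@H]12.[Ag+].[O-][N+](=O)[O-] | intermediate
28 | free (E)-8,9-alkene with the same sense of twist (C4,C6-diol, C2 acetate, C10 OTBS) | O[C@@H]1C/C(C)=C/[C@H](O[Si](C)(C)C(C)(C)C)[C@]2(C)[C@H](OC(C)=O)C[C@@](O)(C(C)C)[C@@H]12 | intermediate
29 | trans-fused 8,9-oxirane (O β at C8, α at C9; C8 methyl α), C4,C6-diol, C2 acetate, C10 OTBS | O[C@@H]1C[C@@]3(C)O[C@@H]3[C@H](O[Si](C)(C)C(C)(C)C)[C@]2(C)[C@H](OC(C)=O)C[C@@](O)(C(C)C)[C@@H]12 | intermediate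
30 | 3,4-dimethoxybenzoyl chloride | COc1ccc(C(Cl)=O)cc1OC | starting material
31 | C6 veratroate of 29 (C2 acetate, C4 hydroxyl, C10 OTBS, trans-fused oxirane) | COc1ccc(C(=O)O[C@@H]2C[C@@]3(C)O[C@@H]3[C@H](O[Si](C)(C)C(C)(C)C)[C@]3(C)[C@H](OC(C)=O)C[C@@](O)(C(C)C)[C@@H]23)cc1OC | intermediate
32 | CNP0197096.3 | COc1ccc(C(=O)O[C@@H]2C[C@@]3(C)O[C@@H]3[C@H](O)[C@]3(C)[C@H](OC(C)=O)C[C@@](O)(C(C)C)[C@@H]23)cc1OC | target

## Step count and least certain steps

Total: 22 steps. Longest linear sequence: 20 steps (steps 1–7 and 10–22); the diazo ester branch (steps 8–9) is 2 steps.

**Step 10 (key step).** Most likely to go wrong is heterolytic opening of the donor–acceptor cyclopropane (silyloxy on C6, ester on C8) to a zwitterion. This would erase the catalyst-set configuration and divert material into five-membered-ring products. The catalyst may also fail to override the substrate's own facial preference, and the electron-rich diazo ester may cyclise before it meets the catalyst.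

Fallback: take the donor off the cyclopropane. From enedione 8, kinetic enolisation with KN(SiMe3)2 and trapping with PhNTf2 should give the dienyl triflate F1, and palladium/formate reduction the vinyl dienone F2. Its terminal vinyl group would be cyclopropanated by the carbenoid from 14 to the divinylcyclopropane F3, using Rh2(TCPTAD)4 [dirhodium tetrakis(N-tetrachlorophthaloyl-(1-adamantyl)glycinate), enantiomer chosen for the configuration of F3], a catalyst of the same family developed for electron-poor alkenes. F3 has no donor on the ring and can only rearrange by the concerted pathway. The product is 18, so the route is rejoined after step 12.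

**Step 19.** This and step 20 are the least certain steps of the route. The risk is that no E isomer accumulates. An (E)-cycloheptene is far above its Z isomer in energy even in the parent ring; here the trans ring fusion resists the twist that keeps the angular methyl outside, and the other twist puts that methyl over the double bond. The twisted excited state may therefore simply return to the Z form. If an E isomer does form, it may revert in the loop or be lost on the silver-loaded silica by proton transfer from the C4 or C6 hydroxyl (transannular ether formation). Poor control of the sense of twist would show at this stage and would lead in step 20 to the diastereomeric trans-fused oxirane.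

Fallback: no capture and no isolation. From 26, batch irradiation at −78 °C (254 nm, methyl benzoate, Et2O/pentane) would give a photostationary mixture that contains 28; dimethyldioxirane added in the dark at −78 °C should consume only the strained isomer and give 29 directly, and recovered 26 is recycled. This gives up the chance to characterise the E isomer and depends on the photostationary ratio.

**Step 20.** The risk is loss of the liberated E-alkene before oxygen transfer, by thermal return to the Z isomer or by hydroxyl-assisted protonation at C9 with capture of the C8 cation. The strained oxirane may also rearrange on work-up (to the C9 ketone or an allylic alcohol).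

Fallback: carry out the isomerisation and oxidation on the hydroxyl-free oxasilolane. From 24, the hydrosilylation of step 18 alone gives 25, which is isolated. Photoisomerisation with AgNO3 capture as in step 19 should give the silver complex of the E-oxasilolane F12; Bu4NCl frees the E-oxasilolane F13, and dimethyldioxirane at −78 °C gives the trans-fused epoxy oxasilolane F14. Tamao–Fleming oxidation (KF, KHCO3, H2O2) then returns to 29. This removes both hydroxyl protons from the neighbourhood of the strained alkene, at the price of a C–Si oxidation in the presence of the oxirane.

**Step 22.** The risk is opening or rearrangement of the strained oxirane, or an acetate shift from O2 to O10, while the hindered neopentyl silyl ether is cleaved slowly.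

Fallback: remove the silyl group before the oxirane exists. From 26, HF·pyridine gives the triol F15. Batch irradiation at −78 °C as in the fallback to step 19 gives the E-triol F16, which dimethyldioxirane converts into the trans-fused epoxy triol F17. Acylation with 30 (1.1 equiv, DMAP, Et3N, −20 °C) at the less hindered C6 hydroxyl (C10 is neopentyl and flanked by the oxirane) returns to 32. This path trades the late desilylation for a site-selective acylation.

**Step 13.** The risk is poor facial selectivity at C2: if the angular methyl outweighs C10 and its silyloxy group, hydride arrives from the α face and the C2 epimer dominates.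

Fallback: inversion in place of selective reduction. From 18 the same reduction would then give the epimeric diol F4, and the deoxygenation of step 14 the epimeric alcohol F5. A Mitsunobu reaction with 4-nitrobenzoic acid (PPh3, DIAD), a known way to invert neopentyl cyclopentanols such as steroidal 17-ols, should give the inverted 4-nitrobenzoate F6. Methanolysis (K2CO3, MeOH) returns to 21.

**Step 18.** The risk is a slow 5-endo hydrosilylation at a trisubstituted alkene flanked by two fully substituted carbons, so that double-bond migration or Si–O cleavage take over.

Fallback: intermolecular hydroboration while C8=C9 is still deactivated as the enoate. From 18, excess BH3·THF followed by NaBO3 reduces C2 and hydroborates C5=C6 from the face opposite the isopropyl and methyl groups, giving the diol ester F7. iBu2AlH then gives the triol F8, and selective mesylation with LiEt3BH reduction the C2,C6-diol F9. Et3SiCl/imidazole silylates the less hindered C6 hydroxyl to the bis(triethylsilyl) ether F10, and acetylation of the C2 hydroxyl gives the acetate F11. HF·pyridine, as in step 16, removes both triethylsilyl groups and returns to 26. This path gives up the tether and depends on intrinsic facial preference and on one selective silylation.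

## Further compounds

F1 | step 10 | dienyl triflate from 8 (C6 enol triflate) | C=C(OS(=O)(=O)C(F)(F)F)C1=C(C)C(=O)C[C@@]1(O[Si](CC)(CC)CC)C(C)C
F2 | step 10 | vinyl dienone, 2-methyl-3-vinyl-4-isopropyl-4-(triethylsilyloxy)cyclopent-2-en-1-one | C=CC1=C(C)C(=O)C[C@@]1(O[Si](CC)(CC)CC)C(C)C
F3 | step 10 | cis-divinylcyclopropane without silyloxy group on C6 | CCOC(=O)[C@@]1(/C=C/O[Si](C)(C)C(C)(C)C)C[C@@H]1C2=C(C)C(=O)C[C@@]2(O[Si](CC)(CC)CC)C(C)C
F4 | step 13 | C2 epimer of diol 19 | OCC1=C[C@H](O[Si](C)(C)C(C)(C)C)[C@]2(C)[C@@H](O)C[C@@](O[Si](CC)(CC)CC)(C(C)C)C2=CC1
F5 | step 13 | C2 epimer of alcohol 21 | CC1=C[C@H](O[Si](C)(C)C(C)(C)C)[C@]2(C)[C@@H](O)C[C@@](O[Si](CC)(CC)CC)(C(C)C)C2=CC1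
F6 | step 13 | C2 4-nitrobenzoate with the configuration of 21 | CC1=C[C@H](O[Si](C)(C)C(C)(C)C)[C@]2(C)[C@H](OC(=O)c3ccc(cc3)[N+](=O)[O-])C[C@@](O[Si](CC)(CC)CC)(C(C)C)C2=CC1
F7 | step 18 | C2,C6-diol with C8 ethyl ester | O[C@@H]1CC(C(=O)OCC)=C[C@H](O[Si](C)(C)C(C)(C)C)[C@]2(C)[C@H](O)C[C@@](O[Si](CC)(CC)CC)(C(C)C)[C@@H]12
F8 | step 18 | triol with C8 hydroxymethyl | O[C@@H]1CC(CO)=C[C@H](O[Si](C)(C)C(C)(C)C)[C@]2(C)[C@H](O)C[C@@](O[Si](CC)(CC)CC)(C(C)C)[C@@H]12
F9 | step 18 | C2,C6-diol with C8 methyl | O[C@@H]1CC(C)=C[C@H](O[Si](C)(C)C(C)(C)C)[C@]2(C)[C@H](O)C[C@@](O[Si](CC)(CC)CC)(C(C)C)[C@@H]12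
F10 | step 18 | C4,C6-bis(triethylsilyl) ether with free C2 hydroxyl | CC[Si](CC)(CC)O[C@@H]1CC(C)=C[C@H](O[Si](C)(C)C(C)(C)C)[C@]2(C)[C@H](O)C[C@@](O[Si](CC)(CC)CC)(C(C)C)[C@@H]12
F11 | step 18 | C2 acetate of the C4,C6-bis(triethylsilyl) ether | CC[Si](CC)(CC)O[C@@H]1CC(C)=C[C@H](O[Si](C)(C)C(C)(C)C)[C@]2(C)[C@H](OC(C)=O)C[C@@](O[Si](CC)(CC)CC)(C(C)C)[C@@H]12
F0 | step 19 | none | none
F12 | step 20 | AgNO3 complex of the (E)-8,9-alkene of oxasilolane 25 | C[Si]3(C)[C@@H]1C/C(C)=C/[C@H](O[Si](C)(C)C(C)(C)C)[C@]2(C)[C@H](OC(C)=O)C[C@@](O3)(C(C)C)[C@@H]12.[Ag+].[O-][N+](=O)[O-]
F13 | step 20 | free (E)-8,9-alkene of oxasilolane 25 | C[Si]3(C)[C@@H]1C/C(C)=C/[C@H](O[Si](C)(C)C(C)(C)C)[C@]2(C)[C@H](OC(C)=O)C[C@@](O3)(C(C)C)[C@@H]12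
F14 | step 20 | trans-fused 8,9-epoxy oxasilolane | C[Si]4(C)[C@@H]1C[C@@]3(C)O[C@@H]3[C@H](O[Si](C)(C)C(C)(C)C)[C@]2(C)[C@H](OC(C)=O)C[C@@](O4)(C(C)C)[C@@H]12
F15 | step 22 | C4,C6,C10-triol with C2 acetate and Z-8,9-alkene | O[C@@H]1CC(C)=C[C@H](O)[C@]2(C)[C@H](OC(C)=O)C[C@@](O)(C(C)C)[C@@H]12
F16 | step 22 | (E)-8,9-alkene of the triol | O[C@@H]1C/C(C)=C/[C@H](O)[C@]2(C)[C@H](OC(C)=O)C[C@@](O)(C(C)C)[C@@H]12
F17 | step 22 | trans-fused 8,9-epoxy triol with C2 acetate | O[C@@H]1C[C@@]3(C)O[C@@H]3[C@H](O)[C@]2(C)[C@H](OC(C)=O)C[C@@](O)(C(C)C)[C@@H]12
A1 | alternative 1 | Z-enal oxime tethered to the cyclopentene | ON=C/C=C(C)\CC(=O)C1C(C)=CC[C@@]1(O[Si](CC)(CC)CC)C(C)C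
A2 | alternative 1 | isoxazoline-fused hydroazulenone | O=C1CC(C)=CC2=NO[C@@H]3C[C@@](O[Si](CC)(CC)CC)(C(C)C)C1[C@]23C
A3 | alternative 2 | acyclic α-diazo methyl ketone with C4–H | CC(=O)C(=[N+]=[N-])[C@](C)([C@@H](O[Si](C)(C)C(C)(C)C)/C=C(/C)I)[C@H](O[Si](CC)(CC)CC)C[C@@H](O[Si](C)(C)C(C)(C)C)C(C)C
A4 | alternative 2 | acetylcyclopentane with tertiary C4 silyl ether | CC(=O)C1[C@](C)([C@@H](O[Si](C)(C)C(C)(C)C)/C=C(/C)I)[C@H](O[Si](CC)(CC)CC)C[C@@]1(O[Si](C)(C)C(C)(C)C)C(C)C
A5 | alternative 3 | anisole-tethered α-methyl diazoketone | CC(=[N+]=[N-])C(=O)C[C@@](O[Si](CC)(CC)CC)(C(C)C)c1ccc(C)cc1OC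
A6 | alternative 3 | bicyclic cycloheptatrienone | COC1=C2[C@](O[Si](CC)(CC)CC)(C(C)C)CC(=O)[C@@]2(C)C=CC(C)=C1
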